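## Analysis of the target

Compound 21 is a furofuran lignan, a cis-fused 3,7-dioxabicyclo[3.3.0]octane. Lignan numbering is used throughout: C7–C8–C9 for the guaiacyl half and C7'–C8'–C9' for the veratryl half, with ring A as O–C7–C8–C8'–C9' and ring B as O–C7'–C8'–C8–C9. The four stereocentres are contiguous (7R, 8S, 7'S, 8'R). The hydroxyl on C8 and the hydrogen on C8' are cis on the convex face, and both aryl groups are exo, on that same face. The aryl groups differ by a single O-methyl group, so there is no usable symmetry; each half must be introduced separately, with the phenol masked. Both benzylic C–O bonds carry electron-rich arenes and ionise in acid, which can turn an exo aryl group into an endo one. In addition, the phenol opens a quinone methide channel at C7, and the tertiary alcohol next to C7 invites 1,2-shifts whenever C7 becomes cationic. The hardest centre is C8, which is fully substituted, oxygenated and flanked by three different carbon branches (C7, C9, C8'). The strategy rests on ring B: the veratryl group on C7' is trans to C9' on C8', and C9' is trans to O8 on C8, so aryl and O8 share one face while C9' and C7 share the other. This alternation is what two successive anti additions to a γ-aryl butenolide deliver, and it leaves C7 and C9' cis, ready for ring A.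

## Retrosynthetic reasoning

**21 to 20 (phenol O–H).** The phenol is traced back to the silyl ether 20. A free phenol would consume organometallic and hydride reagents and would make the C7–O bond much easier to ionise. The silyl ether can be cleaved at silicon at the very end under buffered, non-acidic conditions that leave both benzylic ethers alone.

**20 to 19 to 18 (the two C9–H bonds).** The C9 methylene is traced back through the lactol 19 to the lactone carbonyl of 18. A carbonyl at C9 makes C8 an enolate carbon and C8' an acceptor carbon, so every earlier bond formation depends on it. The forward sequence must remove this oxygen without breaking the C7'–O bond of ring B. It is therefore done in two stages, a partial reduction followed by an ionic reduction at low temperature.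

**18 to 17 (C7–O of ring A).** Ring A is opened at C7–O and not at C9'–O. A cut at C9'–O would demand a configurationally defined C7 carbinol. A cut at C7–O passes through a planar benzylic centre, so both C7 epimers of 17 converge and the bicyclic framework decides the outcome. The forward reaction has to ionise C7 without disturbing the veratryl-bearing C7'.

**17 to 15 (C9'–O and C7–H, with loss of one carbon).** The hydroxymethyl group on C8' is traced back to a vinyl group and the C7 carbinol to an aryl ketone. Vinyl is a small hydroxymethyl surrogate that copper transfers cleanly. Oxidative cleavage and reduction of both carbonyl groups can share one flask.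

**15 to 12 and 13 (C8'–C9' and C8–O).**
- Both bonds are cut together, which removes two stereocentres and leaves C7' as the only one in 12.
- The order of events is fixed by the stereochemistry. Whatever arrives last at the planar C8 enters trans to C9', so oxygen must come last and C7 must already be attached.
- This is why the acceptor carries the aroyl group. The group also raises the electrophilicity of C8' and gives a stabilised enolate that survives until the oxidant is added.

**12 to 10 to 9 (C8=C8').** The alkene is traced back to the selenide 10, made from the β-keto lactone 9. The C7'–H of 12 is benzylic and vinylogous to two carbonyl groups, so the alkene has to be released without base and at low temperature. The thermal syn elimination of the selenoxide 11 meets both conditions, and 10 is a storable precursor.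

**9 to 8 to 5 and 7 (C7–C8).** This bond is cut at the aldehyde oxidation level, as an aldol addition followed by oxidation. An electron-rich benzoate ester would be a poorer electrophile than the lactone itself, and the alkoxide it releases would threaten the aryl silyl ether. Aldehyde 7 comes from 6 by silylation.

**5 to 3 to 1 and 2 (C7'–H and aryl–C7').** The single stereocentre that controls everything else is set by a catalytic enantioselective reduction of the aryl ketone 3. The hydroxy ester 4 then closes to 5. Ketone 3 arises from 1 and 2 by aromatic acylation; the ester form is used because a free acid would not survive the reducing agent.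

## Alternatives that were turned down

**Alternative 1:**
- *Disconnection:* C8–C8' and C7'–O are cut at once. Both rings unravel to the acyclic α-alkoxy ketone A2, whose only stereocentre is C7.
- *Forward key step:* A strong Lewis acid activates the C8 ketone and the cinnamyl alkene attacks through C8' (5-exo, ring A). The silyl ether oxygen on C9 then captures the veratryl-stabilised C7' cation (ring B), giving A1, the pivalate of 21.
- *For it:* Two rings, two bonds and three stereocentres form in one operation, and C9 is already at the ether oxidation level. In step economy and oxidation-state economy it is clearly stronger than the chosen route.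
- *Against it:*
  - C7 of A2 is benzylic and α to the ketone, so it can enolise and racemise under the conditions of the key step.
  - A ketone is a weak Prins electrophile, whereas the same Lewis acid easily ionises the cinnamyl C9'–O bond and the benzylic C7–O bond. Fragmentation therefore competes with cyclisation.
  - Three new centres depend on one centre acting through a flexible transition state, and C7' is fixed by capture of a free cation.
- *Comparison:* The chosen route is longer. However, each new centre is set by its direct neighbour on a rigid five-membered ring, and the failure modes are spread over separate steps.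

**Alternative 2:**
- *Disconnection:* C7–C8 and C7–O are cut, which removes C7 with its arene as aldehyde 7. This leaves the ring B lactone A4, which already carries O8 and a silylated C9' hydroxyl.
- *Forward key step:* A silyl triflate with a tertiary amine converts A4 into its silyl ketene acetal and condenses 7 with the C9' oxygen to an oxocarbenium ion. C8 attacks this ion and gives A3, the O8-silyl ether of 18.
- *For it:*
  - The tether forces the new C7–C8 bond onto the face that carries C9', so the C8 configuration does not rest on a steric bias. This is stronger than the chosen route on that point.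
  - The configurationally fragile butenolide 12 and the ionisation at C7 are both avoided.
- *Against it:*
  - Both C7 and its oxygen lie inside the forming ring, so the closure is 5-endo at the electrophile with poor orbital overlap.
  - The untethered Mukaiyama aldol addition of the ketene acetal to activated 7 should be faster. It would occur trans to C9' and give the C8 epimer that cannot close.
  - Soft enolisation to a tetrasubstituted, oxygenated ketene acetal is slow.
  - A4 already holds three stereocentres and needs a conjugate addition, a hydroxylation and an oxidative cleavage before the key step, and the endgame from A3 is the same. Nothing is saved.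
- *Comparison:* The chosen route gives up the tether but uses open, well-behaved bond formations.

**Alternative 3:**
- *Disconnection:* C8–C8' and C7–O are cut, leading to the epoxy ether A6, which bears a silyl enol ether.
- *Forward key step:* A titanocene reagent of trivalent titanium opens the epoxide by single-electron transfer to a C8' radical. This radical adds 5-exo to C8 (ring B) and leaves a benzylic C7 radical. An oxidative halogen quench then lets the C9' titanium alkoxide capture C7 (ring A), giving A5, the O8-silyl ether of 20.
- *For it:* Both rings form in one flask under neutral conditions that spare acid-labile benzylic ethers, and C9 needs no reduction. It is stronger in brevity and in mildness.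
- *Against it:*
  - A nucleophilic alkyl radical must attack the oxygen-bearing, fully substituted carbon of an electron-rich alkene, a mismatch in polarity and in sterics.
  - The slower cyclisation lets a second equivalent of the metal capture the radical and eliminate the neighbouring titanium alkoxide, so the epoxide is simply deoxygenated.
  - Nothing strongly decides whether C7 or the silyloxy group ends up cis to C9', and only one of these isomers can close ring A.
  - The silyl enol ether is itself sensitive to the halogen quench.
- *Comparison:* The chosen route sets C8 by a polar, sterically readable step on a preformed ring.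

Key step: step 8

Assumption: epimer mixtures at centres that are later erased or reset (C7 and C8 in 8, C8 in 9 to 11, C7 in 17, C9 in 19) are carried forward without separation. TBS stands for tert-butyldimethylsilyl.

## Route

Step 1
Reactants: 1 veratrole (1,2-dimethoxybenzene); 2 methyl 4-chloro-4-oxobutanoate
Product: 3 methyl 4-(3,4-dimethoxyphenyl)-4-oxobutanoate
Conditions: AlCl3 (2.2 equiv), CH2Cl2, 0 °C → rt; ice/aq. HCl
Reagents that add atoms: none
Why: Friedel–Crafts acylation; 1 is attacked para to one methoxy group, and the new acyl group deactivates the ring against a second acylation. The low temperature should avoid demethylation by AlCl3.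

Step 2
Reactants: 3 methyl 4-(3,4-dimethoxyphenyl)-4-oxobutanoate
Product: 5 (S)-5-(3,4-dimethoxyphenyl)dihydrofuran-2(3H)-one, via hydroxy ester 4 (not isolated)
Conditions: (R)-Me-CBS oxazaborolidine [(R)-1-methyl-3,3-diphenyltetrahydro-1H,3H-pyrrolo[1,2-c][1,3,2]oxazaborole] (10 mol %), BH3·SMe2, THF, −20 °C; MeOH; then pyridinium p-toluenesulfonate (cat.), toluene, rt
Reagents that add atoms: none
Why: Corey–Bakshi–Shibata reduction; with the arene as the large group the (R)-catalyst delivers hydride to the Re face and sets C7' as S, and the ester is inert to the borane at this temperature. The lactone closes by acyl substitution, so the benzylic C7'–O bond is never broken; crystallisation of 5 can raise the enantiopurity.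

Step 3
Reactants: 6 vanillin
Product: 7 4-(tert-butyldimethylsilyloxy)-3-methoxybenzaldehyde
Conditions: TBSCl, imidazole, DMF, rt
Reagents that add atoms: tert-butyldimethylsilyl chloride, CC(C)(C)[Si](C)(C)Cl
Why: Standard imidazole-promoted silylation of a phenol; the aryl silyl ether tolerates the enolate, copper, hydride and acid steps that follow.

Step 4
Reactants: 5 (S)-5-(3,4-dimethoxyphenyl)dihydrofuran-2(3H)-one; 7 4-(tert-butyldimethylsilyloxy)-3-methoxybenzaldehyde
Product: 8 (5S)-3-{[4-(tert-butyldimethylsilyloxy)-3-methoxyphenyl](hydroxy)methyl}-5-(3,4-dimethoxyphenyl)dihydrofuran-2(3H)-one (epimers at C7 and C8)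
Conditions: LiN(i-Pr)2 (1.1 equiv), THF, −78 °C; then 7; AcOH, −78 °C
Reagents that add atoms: none
Why: Aldol addition of a lithium lactone enolate to a non-enolisable aromatic aldehyde forms C7–C8. The two new centres do not matter, since C7 becomes sp2 in step 5 and C8 in step 7.

Step 5
Reactants: 8 aldol adduct
Product: 9 (5S)-3-[4-(tert-butyldimethylsilyloxy)-3-methoxybenzoyl]-5-(3,4-dimethoxyphenyl)dihydrofuran-2(3H)-one (C8 epimers and enol)
Conditions: Dess–Martin periodinane (1,1,1-triacetoxy-1,1-dihydro-1,2-benziodoxol-3(1H)-one), CH2Cl2, 0 °C → rt
Reagents that add atoms: none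
Why: Dess–Martin oxidation of a benzylic secondary alcohol; the near-neutral medium should avoid retro-aldol cleavage and dehydration of the β-hydroxy lactone.

Step 6
Reactants: 9 β-keto lactone
Product: 10 (5S)-3-[4-(tert-butyldimethylsilyloxy)-3-methoxybenzoyl]-5-(3,4-dimethoxyphenyl)-3-(phenylselanyl)dihydrofuran-2(3H)-one (C8 epimers)
Conditions: PhSeCl, pyridine, CH2Cl2, 0 °C; cold dilute aq. HCl wash
Reagents that add atoms: benzeneselenenyl chloride, Cl[Se]c1ccccc1
Why: Electrophilic selenenylation of a β-dicarbonyl enol, in which C8 is the only nucleophilic carbon. The quaternary selenide cannot enolise, so it is the last storable compound before the sensitive acceptor.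

Step 7
Reactants: 10 α-phenylselanyl β-keto lactone
Product: 12 (S)-3-[4-(tert-butyldimethylsilyloxy)-3-methoxybenzoyl]-5-(3,4-dimethoxyphenyl)furan-2(5H)-one, via selenoxide 11 (not isolated)
Conditions: 30% aq. H2O2 (excess), CH2Cl2, 0 °C; cold water wash, dried and used at once
Reagents that add atoms: none
Why: Selenoxide syn elimination; only C8' carries a β-hydrogen and one of its two hydrogens is syn in either C8 epimer, so a single alkene should form at or below 0 °C. No base is present, which protects the acidic C7'–H, and the excess peroxide oxidises the expelled selenium species to the seleninic acid so that it cannot add back.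

Step 8
Reactants: 12 (S)-3-aroyl-5-aryl butenolide; 13 vinylmagnesium bromide
Product: 15 (3R,4R,5S)-3-[4-(tert-butyldimethylsilyloxy)-3-methoxybenzoyl]-5-(3,4-dimethoxyphenyl)-3-hydroxy-4-vinyldihydrofuran-2(3H)-one, via magnesium enolate 14 (not isolated)
Conditions: 13 (1.15 equiv), CuBr·SMe2 (15 mol %), THF–Me2S, −78 °C; 12 in THF added slowly; then 2-(phenylsulfonyl)-3-phenyloxaziridine (1.6 equiv), −78 → 0 °C; aq. NH4Cl
Reagents that add atoms: 2-(phenylsulfonyl)-3-phenyloxaziridine, O=S(=O)(c1ccccc1)N1OC1c1ccccc1
Why: Transmetalation of 13 to monovalent copper gives a vinylcuprate that complexes the C8=C8' bond of 12, adds at C8' and reductively eliminates, forming C8'–C9' and leaving the chelated bromomagnesium β-keto lactone enolate 14. C8 of 14 then attacks the oxaziridine oxygen with N–O cleavage, forming C8–O, and the adduct collapses to the alkoxide of 15 and a sulfonimine. The closest known reaction types are copper-catalysed conjugate addition of Grignard reagents to γ-substituted butenolides with trans induction, tandem conjugate addition–enolate oxidation, and N-sulfonyloxaziridine hydroxylation of β-dicarbonyl enolates. No ring is closed; ring B is already present and acts as the rigid template. C8' is controlled by C7', because the veratryl group blocks one face of the flat butenolide and vinyl enters trans to it. C8 is controlled by C8', because the adjacent vinyl group shields its face of the planar enolate more than the 1,3-related pseudoequatorial arene shields the other; the bulky oxidant therefore delivers oxygen trans to vinyl, which leaves C7 cis to C9' as ring A requires. The step needs 1,4-addition to win over 1,2-addition and over removal of C7'–H; this is secured by the double activation of C8', by the electron-rich and therefore sluggish aryl ketone, by copper catalysis at −78 °C and by slow addition of 12 to the reagent. Only a slight excess of 13 is used so that leftover organometallic does not consume the oxidant.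

Step 9
Reactants: 15 hydroxy keto vinyl lactone
Product: 17 (3R,4R,5S)-3-{[4-(tert-butyldimethylsilyloxy)-3-methoxyphenyl](hydroxy)methyl}-5-(3,4-dimethoxyphenyl)-3-hydroxy-4-(hydroxymethyl)dihydrofuran-2(3H)-one (C7 epimers), via keto aldehyde 16 (not isolated)
Conditions: O3, CH2Cl2–MeOH, −78 °C (Sudan red 7B end point); NaBH4, −78 → −20 °C; pH 7 buffer
Reagents that add atoms: ozone, [O-][O+]=O
Why: Ozonolysis with reductive work-up; the terminal alkene reacts faster than the alkoxyarenes and the dye marks the end point. NaBH4 reduces the peroxidic products, the aldehyde 16 and the inductively activated aryl ketone in the same flask. The low temperature and neutral quench limit acyl migration to the new C9' oxygen, and the C7 epimer mixture is harmless because step 10 makes C7 planar.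

Step 10
Reactants: 17 triol lactone
Product: 18 (3S,3aR,6R,6aR)-6-[4-(tert-butyldimethylsilyloxy)-3-methoxyphenyl]-3-(3,4-dimethoxyphenyl)-6a-hydroxytetrahydro-1H,3H-furo[3,4-c]furan-1-one
Conditions: (±)-camphor-10-sulfonic acid (10 mol %), 4 Å molecular sieves, CH2Cl2, 0 °C → rt
Reagents that add atoms: none
Why: Acid-catalysed dehydrative etherification of SN1 type; either C7 epimer ionises to the same aryl-stabilised centre, which the cis-disposed C9' hydroxyl captures in a 5-exo closure of ring A. C7 is set here as R, because in the cis-fused transition state the arene takes the convex side next to O8 and not the space under ring B. Catalytic acid and a short contact time keep the closure kinetic.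

Step 11
Reactants: 18 bicyclic hydroxy lactone
Product: 19 (3S,3aR,6R,6aR)-6-[4-(tert-butyldimethylsilyloxy)-3-methoxyphenyl]-3-(3,4-dimethoxyphenyl)tetrahydro-1H,3H-furo[3,4-c]furan-1,6a-diol (C9 anomers)
Conditions: i-Bu2AlH (3 equiv), CH2Cl2, −78 °C; aq. potassium sodium tartrate
Reagents that add atoms: none
Why: Partial reduction of a lactone to the lactol; the first equivalent deprotonates O8, and the aluminium hemiacetal, chelated by that alkoxide, should persist at −78 °C until hydrolysis.

Step 12
Reactants: 19 lactol
Product: 20 (1S,3aS,4R,6aR)-4-[4-(tert-butyldimethylsilyloxy)-3-methoxyphenyl]-1-(3,4-dimethoxyphenyl)tetrahydro-1H,3H-furo[3,4-c]furan-3a(4H)-ol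
Conditions: Et3SiH (3 equiv), BF3·OEt2 (1.5 equiv), CH2Cl2, −78 → −40 °C; aq. NaHCO3
Reagents that add atoms: none
Why: Ionic hydrogenation of a lactol through its cyclic oxocarbenium ion, a reaction type known for furofuran acetals that carry benzylic ethers. C9 becomes a methylene group, so no stereocentre is at stake, and the low temperature is meant to leave C7–O and C7'–O intact.

Step 13
Reactants: 20 silyl-protected target
Product: 21 (1S,3aS,4R,6aR)-1-(3,4-dimethoxyphenyl)-4-(4-hydroxy-3-methoxyphenyl)tetrahydro-1H,3H-furo[3,4-c]furan-3a(4H)-ol, in lignan numbering 7R,8S,7'S,8'R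
Conditions: n-Bu4NF, AcOH (1:1), THF, 0 °C
Reagents that add atoms: none
Why: Fluoride cleavage of an aryl silyl ether; the acetic acid buffer protonates the phenoxide at once, so that it cannot expel the ring A oxygen from C7 and scramble that centre.

## Compound list

1 | veratrole | COc1ccccc1OC | starting material
2 | methyl 4-chloro-4-oxobutanoate | COC(=O)CCC(=O)Cl | starting material
3 | methyl 4-(3,4-dimethoxyphenyl)-4-oxobutanoate | COC(=O)CCC(=O)c1ccc(OC)c(OC)c1 | intermediate
4 | methyl (S)-4-(3,4-dimethoxyphenyl)-4-hydroxybutanoate (not isolated) | COC(=O)CC[C@H](O)c1ccc(OC)c(OC)c1 | intermediate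
5 | (S)-5-(3,4-dimethoxyphenyl)dihydrofuran-2(3H)-one | O=C1CC[C@@H](c2ccc(OC)c(OC)c2)O1 | intermediate
6 | vanillin | COc1cc(C=O)ccc1O | starting material
7 | 4-(tert-butyldimethylsilyloxy)-3-methoxybenzaldehyde | COc1cc(C=O)ccc1O[Si](C)(C)C(C)(C)C | intermediate
8 | (5S)-aldol adduct, epimers at C7 and C8 | COc1cc(C(O)C2C[C@@H](c3ccc(OC)c(OC)c3)OC2=O)ccc1O[Si](C)(C)C(C)(C)C | intermediate
9 | (5S)-3-aroyl-5-aryl butyrolactone | COc1cc(C(=O)C2C[C@@H](c3ccc(OC)c(OC)c3)OC2=O)ccc1O[Si](C)(C)C(C)(C)C | intermediate
10 | (5S)-3-aroyl-5-aryl-3-(phenylselanyl) butyrolactone | COc1cc(C(=O)C2([Se]c3ccccc3)C[C@@H](c3ccc(OC)c(OC)c3)OC2=O)ccc1O[Si](C)(C)C(C)(C)C | intermediate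
11 | selenoxide of 10 (not isolated) | COc1cc(C(=O)C2([Se](=O)c3ccccc3)C[C@@H](c3ccc(OC)c(OC)c3)OC2=O)ccc1O[Si](C)(C)C(C)(C)C | intermediate
12 | (S)-3-[4-(tert-butyldimethylsilyloxy)-3-methoxybenzoyl]-5-(3,4-dimethoxyphenyl)furan-2(5H)-one | COc1cc(C(=O)C2=C[C@@H](c3ccc(OC)c(OC)c3)OC2=O)ccc1O[Si](C)(C)C(C)(C)C | intermediate
13 | vinylmagnesium bromide | C=C[Mg]Br | starting material
14 | bromomagnesium enolate, vinyl trans to aryl (not isolated) | COc1cc(C(O[Mg]Br)=C2C(=O)O[C@H](c3ccc(OC)c(OC)c3)[C@H]2C=C)ccc1O[Si](C)(C)C(C)(C)C | intermediate
15 | (3R,4R,5S)-3-aroyl-3-hydroxy-4-vinyl-5-aryl butyrolactone | COc1cc(C(=O)[C@]2(O)[C@H](C=C)[C@@H](c3ccc(OC)c(OC)c3)OC2=O)ccc1O[Si](C)(C)C(C)(C)C | intermediate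
16 | (3R,4R,5S)-3-aroyl-4-formyl-3-hydroxy-5-aryl butyrolactone (not isolated) | COc1cc(C(=O)[C@]2(O)[C@H](C=O)[C@@H](c3ccc(OC)c(OC)c3)OC2=O)ccc1O[Si](C)(C)C(C)(C)C | intermediate
17 | (3R,4R,5S)-triol lactone, C7 epimers | COc1cc(C(O)[C@]2(O)[C@H](CO)[C@@H](c3ccc(OC)c(OC)c3)OC2=O)ccc1O[Si](C)(C)C(C)(C)C | intermediate
18 | (3S,3aR,6R,6aR)-6a-hydroxy furofuran-1-one | COc1cc([C@H]2OC[C@@H]3[C@@H](c4ccc(OC)c(OC)c4)OC(=O)[C@]23O)ccc1O[Si](C)(C)C(C)(C)C | intermediate
19 | (3S,3aR,6R,6aR)-lactol, C9 anomers | COc1cc([C@H]2OC[C@@H]3[C@@H](c4ccc(OC)c(OC)c4)OC(O)[C@]23O)ccc1O[Si](C)(C)C(C)(C)C | intermediate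
20 | (1S,3aS,4R,6aR)-silyl-protected target | COc1cc([C@H]2OC[C@@H]3[C@@H](c4ccc(OC)c(OC)c4)OC[C@]23O)ccc1O[Si](C)(C)C(C)(C)C | intermediate
21 | (1S,3aS,4R,6aR)-1-(3,4-dimethoxyphenyl)-4-(4-hydroxy-3-methoxyphenyl)tetrahydro-1H,3H-furo[3,4-c]furan-3a(4H)-ol | COc1cc([C@H]2OC[C@@H]3[C@@H](c4ccc(OC)c(OC)c4)OC[C@]23O)ccc1O | target

## Step count and least certain steps

Total step count: 13. Longest linear sequence: 12 (steps 1, 2 and 4 to 13); step 3 lies on the side branch.

**Step 8 (key step).**
- *Risk:*
  - Facial discrimination in the oxygen transfer may be incomplete, because the face trans to vinyl is also the face that carries the C7' arene.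
  - The chelated magnesium enolate may react sluggishly with the oxidant.
  - The organometallic may abstract a proton from C7' of 12, which would erode the enantiopurity.
- *Fallback:* It sets out from 12 and returns at 15. The two bond formations are separated and reagent control is added to the substrate bias.
  1. The copper-catalysed vinyl transfer is run alone and quenched with acid. This gives (4S,5S)-3-[4-(tert-butyldimethylsilyloxy)-3-methoxybenzoyl]-5-(3,4-dimethoxyphenyl)-4-vinyldihydrofuran-2(3H)-one F1, in which C8 is mobile.
  2. The sodium enolate of F1, made with NaN(SiMe3)2, is hydroxylated with the matched antipode of enantiopure (camphorylsulfonyl)oxaziridine to give 15.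

**Step 7.**
- *Risk:*
  - Configuration at C7' may be lost through proton loss to an achiral 2-oxyfuran. This hydrogen is benzylic and vinylogous to two carbonyl groups.
  - Water or peroxide may add to the doubly activated alkene.
- *Fallback:* It sets out from 5 and returns at 15, avoiding the doubly activated acceptor by bringing in vinyl first, the aroyl group second and oxygen last.
  1. Selenenylation of the enolate of 5 (LiN(i-Pr)2, PhSeCl) gives (5S)-5-(3,4-dimethoxyphenyl)-3-(phenylselanyl)dihydrofuran-2(3H)-one F2.
  2. Oxidation with H2O2 and syn elimination gives the far less acidic (S)-5-(3,4-dimethoxyphenyl)furan-2(5H)-one F3.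
  3. Addition of 13 with CuBr·SMe2 gives (4R,5S)-5-(3,4-dimethoxyphenyl)-4-vinyldihydrofuran-2(3H)-one F4.
  4. Aldol addition to 7 gives the (4S,5S)-hydroxybenzyl lactone F5.
  5. Dess–Martin oxidation gives F1, which is hydroxylated as described for step 8.

**Step 9.**
- *Risk:*
  - The lactone acyl group may migrate from the C7' oxygen to the new C9' alkoxide in the basic borohydride medium.
  - The acyloxy group may β-eliminate from 16 before the aldehyde is reduced.
  - Ozone may attack the dialkoxyarenes.
- *Fallback:* It sets out from 15 and returns at 20, giving up ring B deliberately.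
  1. Ozonolysis followed by exhaustive reduction with LiBH4 (through 16) gives (2S,3R,4S)-1-[4-(tert-butyldimethylsilyloxy)-3-methoxyphenyl]-4-(3,4-dimethoxyphenyl)-2,3-bis(hydroxymethyl)butane-1,2,4-triol F6. Both acyl-migration isomers would converge on F6.
  2. A double acid-catalysed benzylic closure (camphor-10-sulfonic acid, CH2Cl2) forms rings A and B together, with both arenes taking the exo positions.
- *Price:* C7' is reset and not conserved, and closure between C7 and the C7' oxygen may compete.

**Step 10.**
- *Risk:* Ionisation at C7 is retarded by O8, by the C9 carbonyl and by the weaker silyloxy donor. The acid strength required may therefore approach that which ionises the veratryl C7'–O(acyl) bond. The consequences would be epimerisation at C7', a 1,2-shift from C8, or exo/endo equilibration after closure.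
- *Fallback:* It sets out from 17 and returns at 18, and it changes the reactive intermediate.
  1. Buffered n-Bu4NF/AcOH first frees the phenol and gives the (3R,4R,5S)-phenolic triol lactone F7.
  2. F7 loses water under much milder conditions (pyridinium p-toluenesulfonate) through a neutral p-quinone methide. The C9' hydroxyl adds to it in a 5-exo, 1,6 sense and gives the (3S,3aR,6R,6aR)-phenolic bicyclic lactone F8.
  3. Selective silylation of the phenol (TBSCl, imidazole) leads back to 18.

**Step 12.**
- *Risk:* Formation of the C9 oxocarbenium ion is slowed by the adjacent O8. Ionisation of the benzylic ethers by BF3 may then compete, with epimerisation or reductive ring opening as the result.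
- *Fallback:* It sets out from 18 and returns at 20.
  1. LiBH4 opens the lactone and gives (2R,3S,4R)-2-[4-(tert-butyldimethylsilyloxy)-3-methoxyphenyl]-4-[(S)-(3,4-dimethoxyphenyl)(hydroxy)methyl]-3-(hydroxymethyl)tetrahydrofuran-3-ol F9, with ring A intact.
  2. Catalytic camphor-10-sulfonic acid closes the C9 hydroxyl onto C7'. This is the only five-membered closure available, and the arene takes the exo position.

## Further compounds

F1 | step 8 | (4S,5S)-3-[4-(tert-butyldimethylsilyloxy)-3-methoxybenzoyl]-5-(3,4-dimethoxyphenyl)-4-vinyldihydrofuran-2(3H)-one | COc1cc(C(=O)C2[C@H](C=C)[C@@H](c3ccc(OC)c(OC)c3)OC2=O)ccc1O[Si](C)(C)C(C)(C)C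
F2 | step 7 | (5S)-5-(3,4-dimethoxyphenyl)-3-(phenylselanyl)dihydrofuran-2(3H)-one | O=C1O[C@H](c2ccc(OC)c(OC)c2)CC1[Se]c1ccccc1
F3 | step 7 | (S)-5-(3,4-dimethoxyphenyl)furan-2(5H)-one | O=C1C=C[C@@H](c2ccc(OC)c(OC)c2)O1
F4 | step 7 | (4R,5S)-5-(3,4-dimethoxyphenyl)-4-vinyldihydrofuran-2(3H)-one | O=C1C[C@H](C=C)[C@@H](c2ccc(OC)c(OC)c2)O1
F5 | step 7 | (4S,5S)-3-{[4-(tert-butyldimethylsilyloxy)-3-methoxyphenyl](hydroxy)methyl}-5-(3,4-dimethoxyphenyl)-4-vinyldihydrofuran-2(3H)-one | COc1cc(C(O)C2[C@H](C=C)[C@@H](c3ccc(OC)c(OC)c3)OC2=O)ccc1O[Si](C)(C)C(C)(C)C
F6 | step 9 | (2S,3R,4S)-1-[4-(tert-butyldimethylsilyloxy)-3-methoxyphenyl]-4-(3,4-dimethoxyphenyl)-2,3-bis(hydroxymethyl)butane-1,2,4-triol, C1 epimers | COc1cc(C(O)[C@@](O)(CO)[C@H](CO)[C@H](O)c2ccc(OC)c(OC)c2)ccc1O[Si](C)(C)C(C)(C)C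
F7 | step 10 | (3R,4R,5S)-5-(3,4-dimethoxyphenyl)-3-hydroxy-3-[hydroxy(4-hydroxy-3-methoxyphenyl)methyl]-4-(hydroxymethyl)dihydrofuran-2(3H)-one | COc1cc(C(O)[C@]2(O)[C@H](CO)[C@@H](c3ccc(OC)c(OC)c3)OC2=O)ccc1O
F8 | step 10 | (3S,3aR,6R,6aR)-3-(3,4-dimethoxyphenyl)-6a-hydroxy-6-(4-hydroxy-3-methoxyphenyl)tetrahydro-1H,3H-furo[3,4-c]furan-1-one | COc1cc([C@H]2OC[C@@H]3[C@@H](c4ccc(OC)c(OC)c4)OC(=O)[C@]23O)ccc1O
F9 | step 12 | (2R,3S,4R)-2-[4-(tert-butyldimethylsilyloxy)-3-methoxyphenyl]-4-[(S)-(3,4-dimethoxyphenyl)(hydroxy)methyl]-3-(hydroxymethyl)tetrahydrofuran-3-ol | COc1cc([C@H]2OC[C@H]([C@H](O)c3ccc(OC)c(OC)c3)[C@]2(O)CO)ccc1O[Si](C)(C)C(C)(C)C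
A1 | alternative 1 | phenol pivalate of 21 | COc1cc([C@H]2OC[C@@H]3[C@@H](c4ccc(OC)c(OC)c4)OC[C@]23O)ccc1OC(=O)C(C)(C)C
A2 | alternative 1 | (R)-3-(tert-butyldimethylsilyloxy)-1-[(E)-3-(3,4-dimethoxyphenyl)allyloxy]-1-[3-methoxy-4-(pivaloyloxy)phenyl]propan-2-one | COc1cc([C@@H](OC/C=C/c2ccc(OC)c(OC)c2)C(=O)CO[Si](C)(C)C(C)(C)C)ccc1OC(=O)C(C)(C)C
A3 | alternative 2 | O8-tert-butyldimethylsilyl ether of 18 | COc1cc([C@H]2OC[C@@H]3[C@@H](c4ccc(OC)c(OC)c4)OC(=O)[C@]23O[Si](C)(C)C(C)(C)C)ccc1O[Si](C)(C)C(C)(C)C
A4 | alternative 2 | (4R,5S)-3-(tert-butyldimethylsilyloxy)-5-(3,4-dimethoxyphenyl)-4-[(trimethylsilyloxy)methyl]dihydrofuran-2(3H)-one, C3 epimers | COc1ccc([C@H]2OC(=O)C(O[Si](C)(C)C(C)(C)C)[C@@H]2CO[Si](C)(C)C)cc1OC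
A5 | alternative 3 | O8-tert-butyldimethylsilyl ether of 20 | COc1cc([C@H]2OC[C@@H]3[C@@H](c4ccc(OC)c(OC)c4)OC[C@]23O[Si](C)(C)C(C)(C)C)ccc1O[Si](C)(C)C(C)(C)C
A6 | alternative 3 | epoxy ether with a silyl enol ether: 2-{(3,4-dimethoxyphenyl)[2-(tert-butyldimethylsilyloxy)-3-(4-(tert-butyldimethylsilyloxy)-3-methoxyphenyl)allyloxy]methyl}oxirane, C7' arranged in space as in 21 (R by the sequence rule) | COc1cc(C=C(CO[C@H](c2ccc(OC)c(OC)c2)C2CO2)O[Si](C)(C)C(C)(C)C)ccc1O[Si](C)(C)C(C)(C)C
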